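**Retrosynthetic overview**
1. The target is reached last by α-acetoxylation at C5 of an α,β-epoxy ketone; the C4 ketone is carried through the route as a silyl-protected alcohol that derives from the carvone carbonyl.
2. Side chain: the C10–C11 oxirane comes from a reagent-controlled Shi epoxidation of a prenyl group; C8–C9 comes from Brown allylation of an α-methylene aldehyde (made from the isopropenyl CH3) followed by cross-metathesis; both angelates come from mixed-anhydride esterification.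
3. Ring oxygens: the C2–C3 oxirane comes from hydroxyl-directed epoxidation of a cis allylic alcohol; the C1 alcohol comes from bulky-hydride reduction of an enone made by allylic oxidation of cis-carveol silyl ether.
4. The carbocycle and C6 are bought as (R)-(−)-carvone. Order of ring formation: cyclohexane (chiral pool), then ring oxirane (step 5), then side-chain oxirane (step 11).

Assumption: ring atoms carry the target's numbers (C1 CH–OAng, C2–C3 oxirane with CH3 on C3, C4 C=O, C5 CH–OAc, C6 CH–side chain; side chain C7(=C14H2)–C8–C9–C10–C11), Ang = (Z)-2-methylbut-2-enoyl, TBS = tert-butyldimethylsilyl, and (+)-Ipc2B(allyl) solution, angelic acid and the ent-Shi ketone are purchased.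

**Step 1**
Reactants: 1 (R)-(−)-carvone
Product: 2 (−)-cis-carveol [(1R,5R)-2-methyl-5-(prop-1-en-2-yl)cyclohex-2-en-1-ol]
Conditions: NaBH4, CeCl3·7H2O, MeOH, −78 °C → 0 °C
Reagents that add atoms: none
Why: Luche 1,2-reduction; hydride attacks the enone carbonyl axially, so the new C4 carbinol (R) is cis to the C6 isopropenyl group, and this centre only serves as a masked form of the later C4 ketone.

**Step 2**
Reactants: 2 (−)-cis-carveol
Product: 3 cis-carveol tert-butyldimethylsilyl ether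
Conditions: t-BuMe2SiCl, imidazole, DMF, rt
Reagents that add atoms: tert-butyldimethylsilyl chloride, CC(C)(C)[Si](C)(C)Cl
Why: Imidazole-promoted silylation masks the C4 oxygen so that it survives the oxidations, the hydride and the esterifications that follow.

**Step 3**
Reactants: 3 cis-carveol tert-butyldimethylsilyl ether
Product: 4 (4R,6R)-4-(TBSO)-3-methyl-6-(prop-1-en-2-yl)cyclohex-2-en-1-one
Conditions: CrO3, 3,5-dimethylpyrazole, CH2Cl2, −20 °C
Reagents that add atoms: chromium trioxide, O=[Cr](=O)=O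
Why: Allylic C–H oxidation with the CrO3·3,5-dimethylpyrazole complex turns the ring CH2 next to the CH= end of the trisubstituted alkene into the conjugated ketone (the site selectivity seen in valencene and Δ5-steroid oxidations), leaving the isopropenyl group and C6 untouched.

**Step 4**
Reactants: 4 (4R,6R)-4-(TBSO)-3-methyl-6-(prop-1-en-2-yl)cyclohex-2-en-1-one
Product: 5 (1R,4R,6R)-4-(TBSO)-3-methyl-6-(prop-1-en-2-yl)cyclohex-2-en-1-ol
Conditions: LiBH(s-Bu)3, THF, −78 °C; then aq. NaOH, H2O2, 0 °C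
Reagents that add atoms: none
Why: 1,2-Reduction of the β,β-disubstituted enone by the bulky trialkylborohydride occurs by equatorial attack, giving the axial C1 alcohol cis to the equatorial C6 isopropenyl group, as in the reduction of isopiperitenone to cis-isopiperitenol.

**Step 5**
Reactants: 5 (1R,4R,6R)-4-(TBSO)-3-methyl-6-(prop-1-en-2-yl)cyclohex-2-en-1-ol
Product: 6 (1S,2S,3S,4R,6R)-4-(TBSO)-2,3-epoxy-3-methyl-6-(prop-1-en-2-yl)cyclohexan-1-ol
Conditions: VO(acac)2 (2 mol%), t-BuOOH, CH2Cl2, 0 °C → rt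
Reagents that add atoms: tert-butyl hydroperoxide, CC(C)(C)OO
Why: Hydroxyl-directed vanadium-catalysed (Sharpless–Michaelson) epoxidation; the vanadate ester of the pseudoaxial C1 alcohol delivers oxygen to the same face of the adjacent alkene, setting C2 and C3 cis to C1–O, much faster than reaction at the isopropenyl group.

**Step 6**
Reactants: 6 (1S,2S,3S,4R,6R)-4-(TBSO)-2,3-epoxy-3-methyl-6-(prop-1-en-2-yl)cyclohexan-1-ol
Product: 7 C1 angelate of 6
Conditions: angelic acid, 2,4,6-Cl3C6H2COCl, Et3N, toluene, rt; then 6, 80 °C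
Reagents that add atoms: angelic acid [(Z)-2-methylbut-2-enoic acid], C/C=C(/C)C(=O)O
Why: Yamaguchi-type esterification through the mixed 2,4,6-trichlorobenzoic anhydride, run without DMAP, acylates the hindered alcohol while avoiding Z-to-E (angelate-to-tiglate) isomerisation; no stereocentre is touched.

**Step 7**
Reactants: 7 C1 angelate of 6
Product: 9 α-methylene aldehyde [6-(3-oxoprop-1-en-2-yl) analogue of 7], via primary allylic alcohol 8 (not isolated)
Conditions: SeO2 (0.5 equiv), t-BuOOH, CH2Cl2, rt; then MnO2, CH2Cl2, rt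
Reagents that add atoms: tert-butyl hydroperoxide, CC(C)(C)OO (oxygen source, relayed by selenium dioxide, O=[Se]=O)
Why: Riley allylic oxidation (ene reaction then [2,3]-sigmatropic shift) hydroxylates the CH3 of the only electron-rich alkene in preference to the hindered C6–H, and MnO2 oxidises the allylic alcohol to the enal.

**Step 8**
Reactants: 9 α-methylene aldehyde
Product: 11 homoallylic alcohol [6-((3R)-3-hydroxyhexa-1,5-dien-2-yl) analogue of 7], via diisopinocampheylborinate ester 10 (not isolated)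
Conditions: (+)-Ipc2B(allyl), Et2O, −78 °C; then NaBO3·4H2O, THF/H2O, rt
Reagents that add atoms: (+)-B-allyldiisopinocampheylborane, C=CCB([C@H]1C[C@H]2C[C@@H]([C@@H]1C)C2(C)C)[C@H]1C[C@H]2C[C@@H]([C@@H]1C)C2(C)C (allyl group of 11; boryl group of 10 only)
Why: Brown allylboration through a chair Zimmerman–Traxler transition state; the reagent derived from (−)-α-pinene adds allyl to the Re face of the aldehyde under reagent control, setting C8 as (R).

**Step 9**
Reactants: 11 homoallylic alcohol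
Product: 12 prenyl carbinol [6-((3R)-3-hydroxy-6-methylhepta-1,5-dien-2-yl) analogue of 7]
Conditions: (H2IMes)(PCy3)Cl2Ru=CHPh (second-generation Grubbs catalyst, 5 mol%), 2-methylbut-2-ene (excess), CH2Cl2, 40 °C
Reagents that add atoms: 2-methylbut-2-ene, CC=C(C)C
Why: Olefin cross-metathesis exchanges the terminal CH2 for an isopropylidene unit; the 1,1-disubstituted alkene and the angelate are too hindered and electron-poor to take part.

**Step 10**
Reactants: 12 prenyl carbinol
Product: 13 bis-angelate [C8–OAng analogue of 12]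
Conditions: angelic acid, 2,4,6-Cl3C6H2COCl, Et3N, toluene, rt; then 12, 80 °C
Reagents that add atoms: angelic acid [(Z)-2-methylbut-2-enoic acid], C/C=C(/C)C(=O)O
Why: Same DMAP-free Yamaguchi-type esterification as step 6; acylating C8–OH before epoxidation also removes the hydroxyl that could otherwise open the neighbouring oxirane.

**Step 11**
Reactants: 13 bis-angelate
Product: 14 side-chain (10S)-epoxide of 13
Conditions: ent-Shi ketone (from L-sorbose, 30 mol%), Oxone (2KHSO5·KHSO4·K2SO4), K2CO3, Bu4NHSO4, MeCN/CH2(OMe)2/aq. Na2B4O7 buffer, 0 °C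
Reagents that add atoms: potassium peroxymonosulfate (active component of Oxone), [K+].[O-]S(=O)(=O)OO
Why: Shi asymmetric epoxidation; the chiral dioxirane reacts through a spiro transition state only with the most electron-rich (trisubstituted) alkene, and the ketone enantiomeric to the D-fructose-derived one gives the (S)-oxirane at C10 under reagent control.

**Step 12**
Reactants: 14 side-chain (10S)-epoxide of 13
Product: 15 C4 alcohol
Conditions: Bu4NF, THF, 0 °C → rt
Reagents that add atoms: none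
Why: Fluoride-mediated desilylation frees the C4 hydroxyl; the esters and both oxiranes are inert, and the cis relationship of C4–O to the ring oxirane rules out Payne rearrangement.

**Step 13**
Reactants: 15 C4 alcohol
Product: 16 α,β-epoxy ketone
Conditions: Dess–Martin periodinane, pyridine, CH2Cl2, 0 °C → rt
Reagents that add atoms: none
Why: Dess–Martin oxidation under buffered conditions gives the C4 ketone without disturbing the acid-sensitive side-chain oxirane; the C4 stereocentre from step 1 is erased here.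

**Step 14**
Reactants: 16 α,β-epoxy ketone
Product: 18 CNP0407453.2 (target), via trimethylsilyl enol ether 17 (not isolated)
Conditions: LiN(SiMe3)2, Me3SiCl, THF, −78 °C; then Pb(OAc)4, CH2Cl2, −20 → 0 °C
Reagents that add atoms: lead tetraacetate, CC(=O)O[Pb](OC(C)=O)(OC(C)=O)OC(C)=O (acetoxy group of 18); chlorotrimethylsilane, C[Si](C)(C)Cl (silyl group of 17 only)
Why: Kinetic enolisation can only go towards C5 because C3 is quaternary, and Rubottom-type oxidation of the silyl enol ether with Pb(OAc)4 delivers acetate to the face opposite the bulky C6 side chain, setting C5 as (S), trans to C6.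

**Compound list**
1 | (R)-(−)-carvone [(5R)-2-methyl-5-(prop-1-en-2-yl)cyclohex-2-en-1-one] | C=C(C)[C@@H]1CC=C(C)C(=O)C1 | starting material
2 | (−)-cis-carveol [(1R,5R)-2-methyl-5-(prop-1-en-2-yl)cyclohex-2-en-1-ol, OH cis to isopropenyl] | C=C(C)[C@@H]1CC=C(C)[C@H](O)C1 | intermediate
3 | tert-butyldimethyl{[(1R,5R)-2-methyl-5-(prop-1-en-2-yl)cyclohex-2-en-1-yl]oxy}silane | C=C(C)[C@@H]1CC=C(C)[C@H](O[Si](C)(C)C(C)(C)C)C1 | intermediate
4 | (4R,6R)-4-[(tert-butyldimethylsilyl)oxy]-3-methyl-6-(prop-1-en-2-yl)cyclohex-2-en-1-one | C=C(C)[C@@H]1C(=O)C=C(C)[C@H](O[Si](C)(C)C(C)(C)C)C1 | intermediate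
5 | (1R,4R,6R)-4-[(tert-butyldimethylsilyl)oxy]-3-methyl-6-(prop-1-en-2-yl)cyclohex-2-en-1-ol (OH, OTBS and isopropenyl all cis) | C=C(C)[C@@H]1[C@H](O)C=C(C)[C@H](O[Si](C)(C)C(C)(C)C)C1 | intermediate
6 | (1S,2S,3S,4R,6R)-4-[(tert-butyldimethylsilyl)oxy]-2,3-epoxy-3-methyl-6-(prop-1-en-2-yl)cyclohexan-1-ol (oxirane cis to OH) | C=C(C)[C@@H]1[C@H](O)[C@@H]2O[C@]2(C)[C@H](O[Si](C)(C)C(C)(C)C)C1 | intermediate
7 | (1S,2S,3S,4R,6R)-4-[(tert-butyldimethylsilyl)oxy]-2,3-epoxy-3-methyl-6-(prop-1-en-2-yl)cyclohexyl (Z)-2-methylbut-2-enoate | C=C(C)[C@@H]1[C@H](OC(=O)/C(C)=C\C)[C@@H]2O[C@]2(C)[C@H](O[Si](C)(C)C(C)(C)C)C1 | intermediate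
8 | (1S,2S,3S,4R,6R)-4-[(tert-butyldimethylsilyl)oxy]-2,3-epoxy-6-(3-hydroxyprop-1-en-2-yl)-3-methylcyclohexyl angelate | C=C(CO)[C@@H]1[C@H](OC(=O)/C(C)=C\C)[C@@H]2O[C@]2(C)[C@H](O[Si](C)(C)C(C)(C)C)C1 | intermediate (not isolated)
9 | (1S,2S,3S,4R,6R)-4-[(tert-butyldimethylsilyl)oxy]-2,3-epoxy-3-methyl-6-(3-oxoprop-1-en-2-yl)cyclohexyl angelate | C=C(C=O)[C@@H]1[C@H](OC(=O)/C(C)=C\C)[C@@H]2O[C@]2(C)[C@H](O[Si](C)(C)C(C)(C)C)C1 | intermediate
10 | bis(isopinocampheyl)borinate of alcohol 11 (O–B(Ipc)2 on C8, Ipc groups from (−)-α-pinene) | C=C([C@@H]1[C@H](OC(=O)/C(C)=C\C)[C@@H]2O[C@]2(C)[C@H](O[Si](C)(C)C(C)(C)C)C1)[C@@H](CC=C)OB([C@H]1C[C@H]2C[C@@H]([C@@H]1C)C2(C)C)[C@H]1C[C@H]2C[C@@H]([C@@H]1C)C2(C)C | intermediate (not isolated)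
11 | (1S,2S,3S,4R,6R)-4-[(tert-butyldimethylsilyl)oxy]-2,3-epoxy-6-[(3R)-3-hydroxyhexa-1,5-dien-2-yl]-3-methylcyclohexyl angelate | C=C([C@@H]1[C@H](OC(=O)/C(C)=C\C)[C@@H]2O[C@]2(C)[C@H](O[Si](C)(C)C(C)(C)C)C1)[C@@H](CC=C)O | intermediate
12 | (1S,2S,3S,4R,6R)-4-[(tert-butyldimethylsilyl)oxy]-2,3-epoxy-6-[(3R)-3-hydroxy-6-methylhepta-1,5-dien-2-yl]-3-methylcyclohexyl angelate | C=C([C@@H]1[C@H](OC(=O)/C(C)=C\C)[C@@H]2O[C@]2(C)[C@H](O[Si](C)(C)C(C)(C)C)C1)[C@@H](CC=C(C)C)O | intermediate
13 | (1S,2S,3S,4R,6R)-6-[(3R)-3-(angeloyloxy)-6-methylhepta-1,5-dien-2-yl]-4-[(tert-butyldimethylsilyl)oxy]-2,3-epoxy-3-methylcyclohexyl angelate | C=C([C@@H]1[C@H](OC(=O)/C(C)=C\C)[C@@H]2O[C@]2(C)[C@H](O[Si](C)(C)C(C)(C)C)C1)[C@@H](CC=C(C)C)OC(=O)/C(C)=C\C | intermediate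
14 | (1S,2S,3S,4R,6R)-6-{(3R)-3-(angeloyloxy)-4-[(2S)-3,3-dimethyloxiran-2-yl]but-1-en-2-yl}-4-[(tert-butyldimethylsilyl)oxy]-2,3-epoxy-3-methylcyclohexyl angelate | C=C([C@@H]1[C@H](OC(=O)/C(C)=C\C)[C@@H]2O[C@]2(C)[C@H](O[Si](C)(C)C(C)(C)C)C1)[C@@H](C[C@@H]1OC1(C)C)OC(=O)/C(C)=C\C | intermediate
15 | (1S,2S,3R,4R,6R)-6-{(3R)-3-(angeloyloxy)-4-[(2S)-3,3-dimethyloxiran-2-yl]but-1-en-2-yl}-2,3-epoxy-4-hydroxy-3-methylcyclohexyl angelate | C=C([C@@H]1[C@H](OC(=O)/C(C)=C\C)[C@@H]2O[C@]2(C)[C@H](O)C1)[C@@H](C[C@@H]1OC1(C)C)OC(=O)/C(C)=C\C | intermediate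
16 | (1S,2S,3S,6R)-6-{(3R)-3-(angeloyloxy)-4-[(2S)-3,3-dimethyloxiran-2-yl]but-1-en-2-yl}-2,3-epoxy-3-methyl-4-oxocyclohexyl angelate | C=C([C@@H]1[C@H](OC(=O)/C(C)=C\C)[C@@H]2O[C@]2(C)C(=O)C1)[C@@H](C[C@@H]1OC1(C)C)OC(=O)/C(C)=C\C | intermediate
17 | (1S,2S,3S,6R)-6-{(3R)-3-(angeloyloxy)-4-[(2S)-3,3-dimethyloxiran-2-yl]but-1-en-2-yl}-2,3-epoxy-3-methyl-4-[(trimethylsilyl)oxy]cyclohex-4-en-1-yl angelate | C=C([C@@H]1[C@H](OC(=O)/C(C)=C\C)[C@@H]2O[C@]2(C)C(O[Si](C)(C)C)=C1)[C@@H](C[C@@H]1OC1(C)C)OC(=O)/C(C)=C\C | intermediate (not isolated)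
18 | CNP0407453.2: (1S,2S,3S,5S,6R)-5-acetoxy-6-{(3R)-3-(angeloyloxy)-4-[(2S)-3,3-dimethyloxiran-2-yl]but-1-en-2-yl}-2,3-epoxy-3-methyl-4-oxocyclohexyl angelate | C=C([C@@H]1[C@H](OC(=O)/C(C)=C\C)[C@@H]2O[C@]2(C)C(=O)[C@H]1OC(C)=O)[C@@H](C[C@@H]1OC1(C)C)OC(=O)/C(C)=C\C | target

**Totals**
Total step count: 14. Longest linear sequence: 14 steps (fully linear from 1).

**Steps most likely to fail**

Step 3 (site-selective allylic oxidation of 3). The oxidant may also attack the silyloxy-bearing C–H or the isopropenyl group. The fallback sets out from 3. A Schenck ene reaction with singlet oxygen (O2, tetraphenylporphyrin, hν, CH2Cl2, 0 °C) puts oxygen on C3 and shifts the alkene to C1=C2, giving tertiary allylic hydroperoxide F1 (drawn with the hydroperoxide anti to the silyloxy group; this centre is lost again). PPh3 reduces it to tertiary allylic alcohol F2. Babler–Dauben oxidative 1,3-transposition with pyridinium chlorochromate, (C5H5NH)[CrO3Cl], in CH2Cl2 then moves oxygen to C1 and comes back to the route at 4.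

Step 7 (SeO2 oxidation of the isopropenyl CH3 in the functionalised intermediate 7). Conversion may be low, or selenium species may isomerise the angelate. The fallback sets out from 7. Ene-type chlorination with hypochlorous acid generated from Ca(OCl)2 and solid CO2 (CH2Cl2/H2O, 0 °C) gives allylic chloride F3. Ganem oxidation with N-methylmorpholine N-oxide in MeCN converts the CH2Cl group into the aldehyde and comes back to the route at 9.

Step 14 (late-stage acetoxylation next to the epoxy ketone in the presence of two angelates and two oxiranes). Pb(OAc)4 may give poor conversion or attack an alkene. The fallback sets out from 16. The potassium enolate (KN(SiMe3)2, THF, −78 °C) is hydroxylated with 2-(phenylsulfonyl)-3-phenyloxaziridine (Davis reagent), again anti to the C6 side chain, giving α-hydroxy ketone F4. Acetylation with Ac2O, pyridine and catalytic DMAP at 0 °C comes back to the route at 18.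

**Further compounds**
F1 | step 3 | tertiary allylic hydroperoxide: (1R,4S)-1-hydroperoxy-1-methyl-4-(prop-1-en-2-yl)-6-(TBSO)cyclohex-2-ene skeleton, OOH on C3 of the route numbering, alkene C1=C2 | C=C(C)[C@@H]1C=C[C@@](C)(OO)[C@H](O[Si](C)(C)C(C)(C)C)C1
F2 | step 3 | tertiary allylic alcohol corresponding to F1 (OH on C3, alkene C1=C2) | C=C(C)[C@@H]1C=C[C@@](C)(O)[C@H](O[Si](C)(C)C(C)(C)C)C1
F3 | step 7 | allylic chloride: 6-(3-chloroprop-1-en-2-yl) analogue of 7 | C=C(CCl)[C@@H]1[C@H](OC(=O)/C(C)=C\C)[C@@H]2O[C@]2(C)[C@H](O[Si](C)(C)C(C)(C)C)C1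
F4 | step 14 | α-hydroxy ketone: (5S)-5-hydroxy analogue of 16 (5-deacetyl target) | C=C([C@@H]1[C@H](OC(=O)/C(C)=C\C)[C@@H]2O[C@]2(C)C(=O)[C@H]1O)[C@@H](C[C@@H]1OC1(C)C)OC(=O)/C(C)=C\C
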